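Assumption: methyl (R)-lactate (the ester of fermentation D-lactic acid) is taken as a cheap, commercially available chiral starting material; the target is the trans-(2S,3S) isomer as drawn.

**Retrosynthetic overview**
1. The (E)-enal is unmasked last from a terminal allyl group by DDQ oxidation of allyl-benzodioxane 17.
2. The 1,4-dioxane ring (the only ring formed and kept) is closed at O1–C2 by an intramolecular Mitsunobu reaction with inversion on erythro alcohol 16; C2 is set by a chelation-controlled reduction directed by the lactate-derived C3.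
3. The aryl ketone comes from a 3,4,5-trimethoxyphenyl Grignard reagent and benzodioxinone lactone 11 (a temporary ring); 11 comes from Dakin oxidation of a salicylaldehyde ether.
4. The C3–O4 bond comes from a Mitsunobu inversion of methyl (R)-lactate with phenol 6.
5. The arene–side-chain C–C bond is made first, by an aromatic para-Claisen rearrangement ([3,3] Claisen, then [3,3] Cope) of O-allyl-o-vanillin.

**Route**

Step 1
Reactants: 1 2-hydroxy-3-methoxybenzaldehyde (o-vanillin); 2 allyl bromide
Product: 3 2-(allyloxy)-3-methoxybenzaldehyde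
Conditions: K2CO3, DMF, rt
Reagents that add atoms: none
Why: Williamson ether synthesis, in which the phenoxide of 1 displaces bromide from the SN2-reactive allyl bromide; no stereocenter is involved.

Step 2
Reactants: 3 2-(allyloxy)-3-methoxybenzaldehyde
Product: 6 5-allyl-2-hydroxy-3-methoxybenzaldehyde, via ortho-dienone 4 (not isolated), via para-dienone 5 (not isolated)
Conditions: PhNEt2, 200 °C, sealed tube, 3 h
Reagents that add atoms: none
Why: aromatic para-Claisen rearrangement, in which both ortho positions are blocked, so the [3,3] shift to 4 is followed by a Cope [3,3] shift to the para carbon (5) and tautomerisation, forming the arene–side-chain C–C bond with no stereocenter left.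

Step 3
Reactants: 6 5-allyl-2-hydroxy-3-methoxybenzaldehyde; 7 methyl (R)-lactate
Product: 8 methyl (2S)-2-(4-allyl-2-formyl-6-methoxyphenoxy)propanoate
Conditions: PPh3, DIAD, THF, 0 °C to rt
Reagents that add atoms: none
Why: Mitsunobu etherification, in which the acidic phenol displaces the activated α-carbonyl alcohol of 7 by SN2 with clean inversion, so (R)-lactate becomes the (S)-aryloxypropanoate that is C3 of the target.

Step 4
Reactants: 8 methyl (2S)-2-(4-allyl-2-formyl-6-methoxyphenoxy)propanoate
Product: 11 (3S)-7-allyl-5-methoxy-3-methyl-1,4-benzodioxin-2(3H)-one, via aryl formate 9 (not isolated), via phenol ester 10 (not isolated)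
Conditions: 30% H2O2, cat. H2SO4, MeOH, rt; Na2S2O3 quench, solvent switch; then cat. p-TsOH, PhMe, 90 °C, 4 Å MS (−MeOH)
Reagents that add atoms: hydrogen peroxide, OO
Why: acid-catalysed Dakin (Baeyer–Villiger) oxidation, in which the ortho-alkoxyaryl group migrates to oxygen, the formate is methanolysed and the freed phenol lactonises onto the neighbouring ester; peroxide under acid leaves the terminal alkene and the α-stereocenter untouched.

Step 5
Reactants: 11 (3S)-7-allyl-5-methoxy-3-methyl-1,4-benzodioxin-2(3H)-one; 12 5-bromo-1,2,3-trimethoxybenzene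
Product: 15 (2S)-2-(4-allyl-2-hydroxy-6-methoxyphenoxy)-1-(3,4,5-trimethoxyphenyl)propan-1-one, via aryl Grignard reagent 13 (not isolated), via magnesium hemiketalate 14 (not isolated)
Conditions: 12, Mg, cat. I2, THF, reflux; then add 1.05 equiv to 11, THF, −78 °C; NH4Cl (aq) at −78 °C
Reagents that add atoms: none
Why: Grignard acylation by an activated aryl lactone, in which the adduct is held as chelated hemiketalate 14 until the cold quench so only one aryl group adds, and the low temperature and low basicity leave C3 unepimerised (15 equilibrates with its cyclic hemiketal).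

Step 6
Reactants: 15 (2S)-2-(4-allyl-2-hydroxy-6-methoxyphenoxy)-1-(3,4,5-trimethoxyphenyl)propan-1-one
Product: 16 5-allyl-2-{[(1R,2S)-1-hydroxy-1-(3,4,5-trimethoxyphenyl)propan-2-yl]oxy}-3-methoxyphenol
Conditions: Zn(BH4)2 (pre-formed, Et2O), Et2O/THF, −20 to 0 °C
Reagents that add atoms: none
Why: chelation-controlled (Cram chelate) ketone reduction, in which divalent zinc anchored on the phenoxide bridges the carbonyl and α-aryloxy oxygens and hydride enters from the side of the small α-H, so the lactate-derived center sets the carbinol as 1R (erythro).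

Step 7
Reactants: 16 5-allyl-2-{[(1R,2S)-1-hydroxy-1-(3,4,5-trimethoxyphenyl)propan-2-yl]oxy}-3-methoxyphenol
Product: 17 (2S,3S)-7-allyl-5-methoxy-3-methyl-2-(3,4,5-trimethoxyphenyl)-2,3-dihydro-1,4-benzodioxine
Conditions: PPh3, DIAD, THF, 0 °C to rt
Reagents that add atoms: none
Why: intramolecular Mitsunobu etherification, a 6-exo SN2 attack of the phenol oxygen on the activated benzylic carbon with inversion (1R becomes 2S), which gives the trans-2,3-disubstituted dioxane ring that is also the thermodynamic isomer.

Step 8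
Reactants: 17 (2S,3S)-7-allyl-5-methoxy-3-methyl-2-(3,4,5-trimethoxyphenyl)-2,3-dihydro-1,4-benzodioxine
Product: 19 (2E)-3-[(2S,3S)-5-methoxy-3-methyl-2-(3,4,5-trimethoxyphenyl)-2,3-dihydro-1,4-benzodioxin-7-yl]prop-2-enal, via cinnamyl alcohol 18 (not isolated)
Conditions: DDQ (2.5 equiv), 1,4-dioxane/H2O (trace AcOH), rt
Reagents that add atoms: water, O
Why: DDQ oxidation of an allylarene, in which hydride is abstracted from the doubly activated benzylic–allylic CH2, water adds at the chain terminus to give 18 and a second DDQ oxidises it to the conjugated (E)-enal (the thermodynamically preferred geometry), without involving the ring stereocenters.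

**Compound list**
1 | 2-hydroxy-3-methoxybenzaldehyde (o-vanillin) | COc1cccc(C=O)c1O | starting material
2 | allyl bromide (3-bromoprop-1-ene) | C=CCBr | starting material
3 | 2-(allyloxy)-3-methoxybenzaldehyde | COc1cccc(C=O)c1OCC=C | intermediate
4 | 6-allyl-2-formyl-6-methoxycyclohexa-2,4-dien-1-one (ortho-dienone, racemic) | O=CC1=CC=CC(CC=C)(OC)C1=O | intermediate
5 | 4-allyl-2-formyl-6-methoxycyclohexa-2,5-dien-1-one (para-dienone) | O=CC1=CC(CC=C)C=C(OC)C1=O | intermediate
6 | 5-allyl-2-hydroxy-3-methoxybenzaldehyde | COc1cc(CC=C)cc(C=O)c1O | intermediate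
7 | methyl (R)-lactate, methyl (2R)-2-hydroxypropanoate | C[C@@H](O)C(=O)OC | starting material
8 | methyl (2S)-2-(4-allyl-2-formyl-6-methoxyphenoxy)propanoate | C[C@H](Oc1c(C=O)cc(CC=C)cc1OC)C(=O)OC | intermediate
9 | methyl (2S)-2-[4-allyl-2-(formyloxy)-6-methoxyphenoxy]propanoate (aryl formate) | C[C@H](Oc1c(OC=O)cc(CC=C)cc1OC)C(=O)OC | intermediate
10 | methyl (2S)-2-(4-allyl-2-hydroxy-6-methoxyphenoxy)propanoate (phenol ester) | C[C@H](Oc1c(O)cc(CC=C)cc1OC)C(=O)OC | intermediate
11 | (3S)-7-allyl-5-methoxy-3-methyl-1,4-benzodioxin-2(3H)-one | C[C@@H]1Oc2c(OC)cc(CC=C)cc2OC1=O | intermediate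
12 | 5-bromo-1,2,3-trimethoxybenzene | COc1cc(Br)cc(OC)c1OC | starting material
13 | (3,4,5-trimethoxyphenyl)magnesium bromide | COc1cc([Mg]Br)cc(OC)c1OC | intermediate
14 | bromomagnesium (3S)-7-allyl-5-methoxy-3-methyl-2-(3,4,5-trimethoxyphenyl)-2,3-dihydro-1,4-benzodioxin-2-olate (hemiketalate, both C2 epimers) | C[C@@H]1Oc2c(OC)cc(CC=C)cc2OC1(O[Mg]Br)c3cc(OC)c(OC)c(OC)c3 | intermediate
15 | (2S)-2-(4-allyl-2-hydroxy-6-methoxyphenoxy)-1-(3,4,5-trimethoxyphenyl)propan-1-one (open form of the cyclic hemiketal) | C[C@H](Oc1c(O)cc(CC=C)cc1OC)C(=O)c1cc(OC)c(OC)c(OC)c1 | intermediate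
16 | 5-allyl-2-{[(1R,2S)-1-hydroxy-1-(3,4,5-trimethoxyphenyl)propan-2-yl]oxy}-3-methoxyphenol (erythro) | C[C@H](Oc1c(O)cc(CC=C)cc1OC)[C@H](O)c1cc(OC)c(OC)c(OC)c1 | intermediate
17 | (2S,3S)-7-allyl-5-methoxy-3-methyl-2-(3,4,5-trimethoxyphenyl)-2,3-dihydro-1,4-benzodioxine (trans) | COc1cc([C@@H]2Oc3cc(CC=C)cc(OC)c3O[C@H]2C)cc(OC)c1OC | intermediate
18 | (2E)-3-[(2S,3S)-5-methoxy-3-methyl-2-(3,4,5-trimethoxyphenyl)-2,3-dihydro-1,4-benzodioxin-7-yl]prop-2-en-1-ol | COc1cc([C@@H]2Oc3cc(/C=C/CO)cc(OC)c3O[C@H]2C)cc(OC)c1OC | intermediate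
19 | (2E)-3-[(2S,3S)-5-methoxy-3-methyl-2-(3,4,5-trimethoxyphenyl)-2,3-dihydro-1,4-benzodioxin-7-yl]prop-2-enal (CNP0258373.1) | COc1cc([C@@H]2Oc3cc(/C=C/C=O)cc(OC)c3O[C@H]2C)cc(OC)c1OC | target

**Totals**
Total step count: 8. Longest linear sequence: 8 steps (from 1 to 19).

**Steps most likely to fail, with fallbacks**

Step 5 (single addition of 13 to lactone 11). The risks are a second addition giving a tertiary alcohol and base-induced epimerisation at C3. The fallback sets out from 11: the lactone is opened with MeNH(OMe)·HCl and i-PrMgCl in THF at −20 °C to the Weinreb amide (2S)-2-(4-allyl-2-hydroxy-6-methoxyphenoxy)-N-methoxy-N-methylpropanamide F1. F1 is then treated with 2.5 equiv of 13 in THF at 0 °C; the first equivalent makes the phenoxide, and the stable N-methoxy chelate rules out a second addition. Work-up gives ketone 15, where the route is rejoined.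

Step 6 (erythro-selective reduction). The ring–chain equilibrium of 15 and the free phenol could erode chelation control and contaminate 16 with its C1 epimer, which would give cis product in step 7. The fallback sets out from 15: NaBH4 in MeOH at 0 °C reduces it without stereocontrol to 16 mixed with its threo epimer 5-allyl-2-{[(1S,2S)-1-hydroxy-1-(3,4,5-trimethoxyphenyl)propan-2-yl]oxy}-3-methoxyphenol F2. The mixture is then cyclised under acid (Amberlyst 15, PhMe, 60 °C) through the 3,4,5-trimethoxybenzyl cation. Both epimers converge under thermodynamic control on the diequatorial trans isomer, so steps 6 and 7 are replaced and the route is rejoined at 17.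

Step 8 (DDQ oxidation of allyl to enal). DDQ could also abstract hydride at the C2–H benzylic ether position, or the sequence could stall at 18. The fallback sets out from 17: the allyl group is isomerised with PdCl2(MeCN)2 (5 mol %, CH2Cl2, 40 °C) to the conjugated alkene (2S,3S)-5-methoxy-3-methyl-7-[(E)-prop-1-enyl]-2-(3,4,5-trimethoxyphenyl)-2,3-dihydro-1,4-benzodioxine F3. Cross-metathesis of F3 with crotonaldehyde (second-generation Hoveyda–Grubbs catalyst, CH2Cl2, 40 °C) then gives the (E)-enal, arriving directly at 19.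

**Further compounds**
F1 | step 5 | (2S)-2-(4-allyl-2-hydroxy-6-methoxyphenoxy)-N-methoxy-N-methylpropanamide | C[C@H](Oc1c(O)cc(CC=C)cc1OC)C(=O)N(C)OC
F2 | step 6 | 5-allyl-2-{[(1S,2S)-1-hydroxy-1-(3,4,5-trimethoxyphenyl)propan-2-yl]oxy}-3-methoxyphenol (threo epimer of 16) | C[C@H](Oc1c(O)cc(CC=C)cc1OC)[C@@H](O)c1cc(OC)c(OC)c(OC)c1
F3 | step 8 | (2S,3S)-5-methoxy-3-methyl-7-[(E)-prop-1-enyl]-2-(3,4,5-trimethoxyphenyl)-2,3-dihydro-1,4-benzodioxine | COc1cc([C@@H]2Oc3cc(/C=C/C)cc(OC)c3O[C@H]2C)cc(OC)c1OC
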